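**Retrosynthesis**
1. Target 15 ← global debenzylation of per-benzyl dimer 14.
2. 14 ← syn-hydroboration/oxidation of the 4-(catechinyl)flav-3-ene 12. Addition anti to the 2-aryl group sets C3-OH and C4-aryl relative to C2.
3. 12 ← aryl propargyl Claisen [3,3] / [1,5]-H / oxa-6π electrocyclization cascade of ether 11. This forms the C4a–C4 bond and the upper-unit pyran ring (the key step).
4. 11 ← Mitsunobu coupling of 3-benzyloxyphenol 10 with propargylic alcohol 9. Alcohol 9 comes from Sonogashira coupling of 8-bromo-penta-O-benzylcatechin 5 (from (+)-catechin 1) with alkynol 8.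
5. Ring order: the catechin rings are bought. The upper-unit pyran ring forms in step 6 from commercial aromatic fragments.

Assumptions:
- NBS brominates 3 at C8 (more nucleophilic and less hindered than C6).
- The 2-epimers from step 6 are diastereomers (the catechin unit is chiral), so they are separable by chromatography.

---

**Step 1**
Reactants: 1 (+)-catechin; 2 benzyl bromide
Product: 3 3,5,7,3′,4′-penta-O-benzyl-(+)-catechin
Conditions: NaH (6 equiv), BnBr (6 equiv), DMF, 0 °C → rt, 12 h
Reagents that add atoms: benzyl bromide, BrCc1ccccc1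
Why: Williamson etherification protects all five OH groups and leaves C2/C3 (2R,3S) untouched.

**Step 2**
Reactants: 3; 4 N-bromosuccinimide
Product: 5 8-bromo-penta-O-benzyl-(+)-catechin
Conditions: NBS (1.05 equiv), CH2Cl2, –78 °C, 1 h
Reagents that add atoms: NBS, O=C1CCC(=O)N1Br (supplies Br)
Why: Electrophilic aromatic bromination goes at the most nucleophilic, least hindered A-ring position (C8), giving the handle for the C4 link; no stereocenter is affected.

**Step 3**
Reactants: 6 3,4-bis(benzyloxy)benzaldehyde; 7 ethynylmagnesium bromide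
Product: 8 1-[3,4-bis(benzyloxy)phenyl]prop-2-yn-1-ol (racemic)
Conditions: HC≡CMgBr (1.5 equiv), THF, 0 °C, 1 h; aq. NH4Cl
Reagents that add atoms: ethynylmagnesium bromide, C#C[Mg]Br (supplies C2H)
Why: Grignard 1,2-addition to the aldehyde. The carbinol centre is racemic and is destroyed in step 6, so it need not be controlled.

**Step 4**
Reactants: 5; 8
Product: 9 Ar′–C≡C–CH(OH)–ArB, where Ar′ is the catechin C8 and ArB is 3,4-bis(benzyloxy)phenyl (mixture of carbinol epimers)
Conditions: Pd(PPh3)2Cl2 (5 mol%), CuI (10 mol%), Et3N, DMF, 80 °C, 12 h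
Reagents that add atoms: none
Why: Sonogashira coupling joins the C8 aryl bromide to the terminal alkyne. Catechin C2′/C3′ are untouched, and the carbinol epimers converge in step 6.

**Step 5**
Reactants: 9; 10 3-(benzyloxy)phenol
Product: 11 aryl propargyl ether, ArA–O–CH(ArB)–C≡C–Ar′
Conditions: PPh3, DIAD, THF, 0 °C → rt, 4 h
Reagents that add atoms: none
Why: Mitsunobu etherification of the phenol at the activated propargylic alcohol gives the Claisen substrate; the propargylic configuration is irrelevant.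

**Step 6**
Reactants: 11
Product: 12 (2S)-2-(3,4-bis(benzyloxy)phenyl)-7-benzyloxy-4-[penta-O-benzylcatechin-8-yl]-2H-chromene (flav-3-ene)
Conditions: CsF (cat.), N,N-diethylaniline, 200 °C, sealed tube, 3 h; chromatography to isolate the (2S)-7-OBn isomer
Reagents that add atoms: none
Why: Aromatic propargyl Claisen [3,3] rearrangement gives an allenyl dienone. A [1,5]-H shift then gives a vinyl-o-quinone methide, and oxa-6π electrocyclization closes the pyran ring. C2 is created on ring closure, biased by the chiral catechin substituent at C4. The closure is reversible at this temperature, and the (2S) diastereomer is separated from its C2 epimer and from any 5-OBn regioisomer.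

**Step 7**
Reactants: 12; H2O2 (13)
Product: 14 per-O-benzyl fisetinidol-(4α,8)-catechin with free upper 3-OH
Conditions: BH3·THF (3 equiv), THF, 0 °C → rt, 3 h; then 3 M NaOH, 30% H2O2, 0 °C, 1 h
Reagents that add atoms: hydrogen peroxide, OO (supplies the C3 oxygen)
Why: Hydroboration–oxidation adds H and B syn across C3=C4 from the face anti to the pseudo-axial 2-aryl group. B goes to C3, giving 3-OH trans to the 2-aryl; H adds to C4, so the catechinyl group ends up trans to 3-OH and cis to the 2-aryl (2,3-trans-3,4-trans, as in the target).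

**Step 8**
Reactants: 14
Product: 15 fisetinidol-(4α,8)-catechin (target)
Conditions: H2 (1 atm), Pd(OH)2/C, THF/MeOH 1:1, rt, 24 h
Reagents that add atoms: none (H2 adds only hydrogen)
Why: Hydrogenolysis removes all eight O-benzyl groups (5 on the catechin unit, 3 on the fisetinidol unit) without touching any stereocenter.

---

**Compound list**

| No. | Name | SMILES | Role |
|---|---|---|---|
| 1 | (+)-catechin (2R,3S) | O[C@H]1Cc2c(O)cc(O)cc2O[C@@H]1c1ccc(O)c(O)c1 | starting material |
| 2 | benzyl bromide | BrCc1ccccc1 | starting material (reagent) |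
| 3 | penta-O-benzyl-(+)-catechin | O(Cc1ccccc1)[C@H]1Cc2c(OCc3ccccc3)cc(OCc3ccccc3)cc2O[C@@H]1c1ccc(OCc2ccccc2)c(OCc2ccccc2)c1 | intermediate |
| 4 | N-bromosuccinimide | O=C1CCC(=O)N1Br | starting material (reagent) |
| 5 | 8-bromo-penta-O-benzyl-(+)-catechin | O(Cc1ccccc1)[C@H]1Cc2c(OCc3ccccc3)cc(OCc3ccccc3)c(Br)c2O[C@@H]1c1ccc(OCc2ccccc2)c(OCc2ccccc2)c1 | intermediate |
| 6 | 3,4-bis(benzyloxy)benzaldehyde | O=Cc1ccc(OCc2ccccc2)c(OCc2ccccc2)c1 | starting material |
| 7 | ethynylmagnesium bromide | C#C[Mg]Br | starting material (reagent) |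
| 8 | 1-[3,4-bis(benzyloxy)phenyl]prop-2-yn-1-ol (racemic) | C#CC(O)c1ccc(OCc2ccccc2)c(OCc2ccccc2)c1 | intermediate |
| 9 | propargylic alcohol Ar′–C≡C–CH(OH)ArB (carbinol epimers) | OC(C#Cc1c(OCc2ccccc2)cc(OCc2ccccc2)c2c1O[C@H](c1ccc(OCc3ccccc3)c(OCc3ccccc3)c1)[C@@H](OCc1ccccc1)C2)c1ccc(OCc2ccccc2)c(OCc2ccccc2)c1 | intermediate |
| 10 | 3-(benzyloxy)phenol | Oc1cccc(OCc2ccccc2)c1 | starting material |
| 11 | aryl propargyl ether | O(c1cccc(OCc2ccccc2)c1)C(C#Cc1c(OCc2ccccc2)cc(OCc2ccccc2)c2c1O[C@H](c1ccc(OCc3ccccc3)c(OCc3ccccc3)c1)[C@@H](OCc1ccccc1)C2)c1ccc(OCc2ccccc2)c(OCc2ccccc2)c1 | intermediate |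
| 12 | (2S)-4-(catechinyl)-2H-chromene (per-O-benzyl) | O(Cc1ccccc1)c1ccc2c(c1)O[C@H](c1ccc(OCc3ccccc3)c(OCc3ccccc3)c1)C=C2c1c(OCc3ccccc3)cc(OCc3ccccc3)c2c1O[C@H](c1ccc(OCc3ccccc3)c(OCc3ccccc3)c1)[C@@H](OCc1ccccc1)C2 | intermediate |
| 13 | hydrogen peroxide | OO | starting material (reagent) |
| 14 | per-O-benzyl fisetinidol-(4α,8)-catechin, upper 3-OH free | O(Cc1ccccc1)c1ccc2c(c1)O[C@H](c1ccc(OCc3ccccc3)c(OCc3ccccc3)c1)[C@@H](O)[C@@H]2c1c(OCc3ccccc3)cc(OCc3ccccc3)c2c1O[C@H](c1ccc(OCc3ccccc3)c(OCc3ccccc3)c1)[C@@H](OCc1ccccc1)C2 | intermediate |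
| 15 | fisetinidol-(4α,8)-catechin | Oc1ccc2c(c1)O[C@H](c1ccc(O)c(O)c1)[C@@H](O)[C@@H]2c1c(O)cc(O)c2c1O[C@H](c1ccc(O)c(O)c1)[C@@H](O)C2 | target |

**Total steps:** 8. **Longest linear sequence:** 7 (1 → 3 → 5 → 9 → 11 → 12 → 14 → 15).

**Three steps most likely to fail**
1. **Step 6 (Claisen/oxa-6π cascade).** Risks are 5- versus 7-OBn regioselectivity, the C2 diastereomer ratio, and possible thermal epimerization at catechin C2′ at 200 °C.
   - Fallback: cyclize ether 11 under Au(I)/Ag(I) catalysis (6-endo hydroarylation, ≤60 °C) to the same chromene, which avoids the thermal cascade.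
2. **Step 4 (Sonogashira on the di-ortho-alkoxy C8 bromide).** The coupling is hindered and may give low yield.
   - Fallback: convert 5 to the 8-lithio species (t-BuLi), formylate, and convert to the 8-ethynyl compound (Ohira–Bestmann). Then add its lithium acetylide to aldehyde 6 to make 9 directly.
3. **Step 7 (hydroboration).** The hindered trisubstituted alkene may react slowly, and the β-aryloxy borane may eliminate to ring-opened alkene.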